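Benzodioxane numbering: O1, C2 (bears syringyl ring A), C3 (bears CH2OH), O4, C4a, C5 (OMe), C6, C7 (E-propenol), C8, C8a. Ring B is the benzo ring, and the target is the trans (2S,3S) isomer.
Enabling feature: ring B has oxygen on three neighbouring carbons (C8a, C4a, C5) and its side chain on C7, para to the central C4a. This matches a cyclohexane-1,3-dione oxygenated at its C2 and substituted at its C5, so ring B can be carried as that dione and aromatised late.
Cuts, in retrosynthetic order: the side-chain alkene at C7 (Wittig), the O–CH3 bond at C5 and the aromaticity of ring B, then O4–C4a and O1–C8a together, and last C2–C3 (aldol).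
Forward order: ring A is bought and C2–C3 is joined by a glycolate aldol. The dioxane ring then closes onto a saturated ring B in one flask (carbene O–H insertion, then acid condensation). Ring B is dehydrogenated and O-methylated, and the C7 ester is extended to the propenol.
Stereochemistry: C2 and C3 are set together in a syn-selective Evans aldol under (R)-4-benzyloxazolidin-2-one. The annulation forms bonds only at oxygen, so threo becomes trans. The E-alkene comes from a stabilised ylide.

Key step: step 8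

Remark on the chemistry: ethyl 3,5-dioxocyclohexane-1-carboxylate is assumed to be purchasable as a bulk intermediate; Ar = 3,5-dimethoxy-4-(triisopropylsilyloxy)phenyl, TIPS = triisopropylsilyl, TES = triethylsilyl, TMS = trimethylsilyl, and locants C2 to C8a always follow the numbering above.

Step 1
Reactants: 1 syringaldehyde (4-hydroxy-3,5-dimethoxybenzaldehyde)
Product: 2 3,5-dimethoxy-4-(triisopropylsilyloxy)benzaldehyde
Conditions: TIPSCl, imidazole, DMF, rt
Reagents that add atoms: triisopropylsilyl chloride CC(C)[Si](Cl)(C(C)C)C(C)C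
Why: Routine imidazole-promoted silylation of a phenol, chosen because the hindered aryl TIPS ether should outlast the boron aldol, hydride, amide base and catalytic acid to come and still leave with fluoride.

Step 2
Reactants: 3 (R)-4-benzyloxazolidin-2-one, 4 benzyloxyacetyl chloride
Product: 5 (R)-4-benzyl-3-(benzyloxyacetyl)oxazolidin-2-one
Conditions: n-BuLi, THF, −78 °C; then 4, −78 → 0 °C
Reagents that add atoms: none
Why: N-acylation of the lithiated oxazolidinone with an acid chloride is the standard entry to Evans imides, and the benzyl ether marks the oxygen that will become O4.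

Step 3
Reactants: 5 (R)-4-benzyl-3-(benzyloxyacetyl)oxazolidin-2-one, 2 3,5-dimethoxy-4-(triisopropylsilyloxy)benzaldehyde
Product: 8 (R)-4-benzyl-3-[(2R,3S)-3-Ar-2-benzyloxy-3-hydroxypropanoyl]oxazolidin-2-one, via boron enolate 6 (not isolated), via boron aldolate 7 (not isolated)
Conditions: Bu2BOTf, Et3N, CH2Cl2, −78 → 0 °C; 2, −78 → 0 °C; then H2O2, MeOH, pH 7 buffer, 0 °C
Reagents that add atoms: none
Why: Evans syn glycolate aldol, in which soft enolisation gives the Z boron enolate 6 that adds to the non-enolisable aldehyde through a chair Zimmerman–Traxler transition state on the face turned away from the benzyl group of the (R)-auxiliary, so that the future C3 (2R) and C2 (3S) are set together in the syn (threo) relationship before oxidative work-up frees 8 from boron.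

Step 4
Reactants: 8 (R)-4-benzyl-3-[(2R,3S)-3-Ar-2-benzyloxy-3-hydroxypropanoyl]oxazolidin-2-one
Product: 9 (1S,2S)-1-Ar-2-(benzyloxy)propane-1,3-diol
Conditions: LiBH4, MeOH (1 equiv), THF, 0 °C
Reagents that add atoms: none
Why: Reductive cleavage of the imide with LiBH4 is the usual way to take an Evans adduct to the primary alcohol, touches neither stereocentre and returns the auxiliary.

Step 5
Reactants: 9 (1S,2S)-1-Ar-2-(benzyloxy)propane-1,3-diol
Product: 11 (1S,2S)-1-Ar-2-benzyloxy-1-(triethylsilyloxy)-3-(triisopropylsilyloxy)propane, via primary silyl ether 10 (not isolated)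
Conditions: TIPSCl (1.05 equiv), imidazole, DMF, 0 °C → rt; then TESCl, rt
Reagents that add atoms: triisopropylsilyl chloride CC(C)[Si](Cl)(C(C)C)C(C)C; triethylsilyl chloride CC[Si](Cl)(CC)CC
Why: Two silylations in one flask that rely on steric discrimination, since TIPSCl takes only the primary hydroxyl and the smaller TESCl then caps the benzylic one, giving ethers of graded acid lability.

Step 6
Reactants: 11 (1S,2S)-1-Ar-2-benzyloxy-1-(triethylsilyloxy)-3-(triisopropylsilyloxy)propane
Product: 12 (1S,2S)-1-Ar-1-(triethylsilyloxy)-3-(triisopropylsilyloxy)propan-2-ol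
Conditions: H2 (1 atm), Pd/C, EtOAc, rt
Reagents that add atoms: none
Why: Hydrogenolysis of an alkyl benzyl ether over Pd/C, run in aprotic EtOAc where TES ethers persist, and expected to spare the crowded secondary benzylic C–O bond at ring A because the unhindered PhCH2–O bond is cleaved far faster.

Step 7
Reactants: 13 ethyl 3,5-dioxocyclohexane-1-carboxylate
Product: 14 ethyl 4-diazo-3,5-dioxocyclohexane-1-carboxylate
Conditions: 4-acetamidobenzenesulfonyl azide, Et3N, MeCN, 0 °C → rt
Reagents that add atoms: 4-acetamidobenzenesulfonyl azide CC(=O)Nc1ccc(cc1)S(=O)(=O)N=[N+]=[N-]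
Why: Regitz diazo transfer to the activated methylene between the two carbonyl groups, which needs only an amine base for cyclic 1,3-diones.

Step 8
Reactants: 12 (1S,2S)-1-Ar-1-(triethylsilyloxy)-3-(triisopropylsilyloxy)propan-2-ol, 14 ethyl 4-diazo-3,5-dioxocyclohexane-1-carboxylate
Product: 17 ethyl (2S,3S)-2-Ar-5-oxo-3-(triisopropylsilyloxymethyl)-2,3,5,6,7,8-hexahydro-1,4-benzodioxine-7-carboxylate (trans; both C7 epimers), via alkoxy dione 15 (not isolated), via hydroxy dione 16 (not isolated)
Conditions: Rh2(OAc)4 (2 mol %), PhF, 80 °C, slow addition of 14 (1.5 equiv); then TsOH·H2O (0.2 equiv), rt → 50 °C, 4 Å MS added late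
Reagents that add atoms: none
Why: Rh2(OAc)4 takes N2 out of 14 and the resulting electrophilic rhodium carbene, centred on the carbon between the two carbonyl groups, is attacked by the one free hydroxyl of 12; proton transfer in the oxonium ylide gives alkoxy dione 15 and with it the O4–C4a bond, which is the known O–H insertion of cyclic 2-diazo-1,3-diones into alcohols. TsOH·H2O then removes the TES group much faster than either TIPS group, and the benzylic hydroxyl of 16 adds to a ring carbonyl in a 6-exo-trig closure and loses water, the ordinary acid-catalysed formation of a vinylogous ester from a 1,3-dione, which makes O1–C8a and closes the dioxane ring as a dioxene. Since both bonds are formed at oxygen, C2 and C3 are not touched and the threo precursor can only give the trans ring; no stereocentre of the target is created, and the one new centre, C7, arises without control as an epimer mixture that step 9 erases. The selectivity that matters is regiochemical (C3 oxygen to C4a, C2 oxygen to C8a) and is enforced by the silyl mask on the C2 oxygen while the carbene is present. The two carbonyl groups of the 5-substituted dione are constitutionally equivalent, so either closure leaves the surviving ketone at C5, next to C4a, where the methoxy group belongs. Fluorobenzene is chosen because it resists the carbene, and the slow addition of 14 keeps carbene dimerisation behind capture by the crowded alcohol.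

Step 9
Reactants: 17 ethyl (2S,3S)-2-Ar-5-oxo-3-(triisopropylsilyloxymethyl)-2,3,5,6,7,8-hexahydro-1,4-benzodioxine-7-carboxylate
Product: 20 ethyl (2S,3S)-2-Ar-5-hydroxy-3-(triisopropylsilyloxymethyl)-2,3-dihydro-1,4-benzodioxine-7-carboxylate, via silyl dienol ether 18 (not isolated), via cross-conjugated dienone 19 (not isolated)
Conditions: LiN(i-Pr)2, THF, −78 °C; TMSCl; solvent change; Pd(OAc)2 (1.1 equiv), MeCN, rt
Reagents that add atoms: none
Why: Saegusa–Ito dehydrogenation, in which kinetic deprotonation at C6 and silylation give 18, Pd(OAc)2 converts it into a palladium enolate that loses the C7 hydrogen to give 19, and this dienone tautomerises at once to the phenol and so erases the C7 centre, while any enolisation toward C8 would converge on the same phenol and the base-and-palladium conditions spare the silyl ethers and the dioxene that hot acidic methanol would endanger.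

Step 10
Reactants: 20 ethyl (2S,3S)-2-Ar-5-hydroxy-3-(triisopropylsilyloxymethyl)-2,3-dihydro-1,4-benzodioxine-7-carboxylate
Product: 21 ethyl (2S,3S)-2-Ar-5-methoxy-3-(triisopropylsilyloxymethyl)-2,3-dihydro-1,4-benzodioxine-7-carboxylate
Conditions: MeI, K2CO3, acetone, rt
Reagents that add atoms: iodomethane CI
Why: Williamson O-methylation of the only free phenol under mild anhydrous carbonate conditions that the doubly flanked aryl TIPS ether should tolerate.

Step 11
Reactants: 21 ethyl (2S,3S)-2-Ar-5-methoxy-3-(triisopropylsilyloxymethyl)-2,3-dihydro-1,4-benzodioxine-7-carboxylate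
Product: 22 [(2S,3S)-2-Ar-5-methoxy-3-(triisopropylsilyloxymethyl)-2,3-dihydro-1,4-benzodioxin-7-yl]methanol
Conditions: i-Bu2AlH (2.5 equiv), CH2Cl2, −78 → 0 °C; aq potassium sodium tartrate
Reagents that add atoms: none
Why: Exhaustive i-Bu2AlH reduction of an aryl ester to the benzylic alcohol is more dependable than an attempt to stop at the aldehyde.

Step 12
Reactants: 22 [(2S,3S)-2-Ar-5-methoxy-3-(triisopropylsilyloxymethyl)-2,3-dihydro-1,4-benzodioxin-7-yl]methanol
Product: 24 ethyl (E)-3-[(2S,3S)-2-Ar-5-methoxy-3-(triisopropylsilyloxymethyl)-2,3-dihydro-1,4-benzodioxin-7-yl]prop-2-enoate, via aldehyde 23 (not isolated)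
Conditions: MnO2 (excess), Ph3P=CHCO2Et, CH2Cl2, rt
Reagents that add atoms: ethyl (triphenylphosphoranylidene)acetate CCOC(=O)C=P(c1ccccc1)(c1ccccc1)c1ccccc1
Why: Tandem oxidation–Wittig olefination, in which MnO2 oxidises only the benzylic alcohol and the stabilised ylide traps aldehyde 23 as it forms, giving the E-alkene as stabilised ylides normally do.

Step 13
Reactants: 24 ethyl (E)-3-[(2S,3S)-2-Ar-5-methoxy-3-(triisopropylsilyloxymethyl)-2,3-dihydro-1,4-benzodioxin-7-yl]prop-2-enoate
Product: 25 (E)-3-[(2S,3S)-2-Ar-5-methoxy-3-(triisopropylsilyloxymethyl)-2,3-dihydro-1,4-benzodioxin-7-yl]prop-2-en-1-ol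
Conditions: i-Bu2AlH (2.5 equiv), CH2Cl2, −78 °C; aq potassium sodium tartrate
Reagents that add atoms: none
Why: 1,2-Reduction of the α,β-unsaturated ester with i-Bu2AlH gives the allylic alcohol without touching the alkene or its geometry.

Step 14
Reactants: 25 (E)-3-[(2S,3S)-2-Ar-5-methoxy-3-(triisopropylsilyloxymethyl)-2,3-dihydro-1,4-benzodioxin-7-yl]prop-2-en-1-ol
Product: 26 (E)-3-[(2S,3S)-2-(4-hydroxy-3,5-dimethoxyphenyl)-3-(hydroxymethyl)-5-methoxy-2,3-dihydro-1,4-benzodioxin-7-yl]prop-2-en-1-ol (target)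
Conditions: Bu4NF (3 equiv), AcOH (3 equiv), THF, 0 °C → rt
Reagents that add atoms: none
Why: Fluoride cleavage of both silyl ethers, buffered with AcOH so that the liberated para-phenol stays protonated and cannot expel O1 from the benzylic C2 and endanger the trans configuration.

Compound list
1 | syringaldehyde | COc1cc(C=O)cc(OC)c1O | starting material
2 | 3,5-dimethoxy-4-(triisopropylsilyloxy)benzaldehyde | COc1cc(C=O)cc(OC)c1O[Si](C(C)C)(C(C)C)C(C)C | intermediate
3 | (R)-4-benzyloxazolidin-2-one | O=C1N[C@H](Cc2ccccc2)CO1 | starting material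
4 | benzyloxyacetyl chloride | O=C(Cl)COCc1ccccc1 | starting material
5 | (R)-4-benzyl-3-(benzyloxyacetyl)oxazolidin-2-one | O=C(COCc1ccccc1)N1C(=O)OC[C@H]1Cc1ccccc1 | intermediate
6 | (Z)-dibutylboron enolate of 5 (formed in the flask) | CCCCB(CCCC)O/C(N1C(=O)OC[C@H]1Cc1ccccc1)=C\OCc1ccccc1 | intermediate
7 | dibutylboron aldolate of 8 (formed in the flask) | COc1cc([C@H](OB(CCCC)CCCC)[C@@H](OCc2ccccc2)C(=O)N2C(=O)OC[C@H]2Cc2ccccc2)cc(OC)c1O[Si](C(C)C)(C(C)C)C(C)C | intermediate
8 | (R)-4-benzyl-3-[(2R,3S)-3-Ar-2-benzyloxy-3-hydroxypropanoyl]oxazolidin-2-one | COc1cc([C@H](O)[C@@H](OCc2ccccc2)C(=O)N2C(=O)OC[C@H]2Cc2ccccc2)cc(OC)c1O[Si](C(C)C)(C(C)C)C(C)C | intermediate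
9 | (1S,2S)-1-Ar-2-(benzyloxy)propane-1,3-diol | COc1cc([C@H](O)[C@@H](OCc2ccccc2)CO)cc(OC)c1O[Si](C(C)C)(C(C)C)C(C)C | intermediate
10 | (1S,2S)-1-Ar-2-benzyloxy-3-(triisopropylsilyloxy)propan-1-ol (formed in the flask) | COc1cc([C@H](O)[C@@H](OCc2ccccc2)CO[Si](C(C)C)(C(C)C)C(C)C)cc(OC)c1O[Si](C(C)C)(C(C)C)C(C)C | intermediate
11 | (1S,2S)-1-Ar-2-benzyloxy-1-(triethylsilyloxy)-3-(triisopropylsilyloxy)propane | COc1cc([C@H](O[Si](CC)(CC)CC)[C@@H](OCc2ccccc2)CO[Si](C(C)C)(C(C)C)C(C)C)cc(OC)c1O[Si](C(C)C)(C(C)C)C(C)C | intermediate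
12 | (1S,2S)-1-Ar-1-(triethylsilyloxy)-3-(triisopropylsilyloxy)propan-2-ol | COc1cc([C@H](O[Si](CC)(CC)CC)[C@@H](O)CO[Si](C(C)C)(C(C)C)C(C)C)cc(OC)c1O[Si](C(C)C)(C(C)C)C(C)C | intermediate
13 | ethyl 3,5-dioxocyclohexane-1-carboxylate | CCOC(=O)C1CC(=O)CC(=O)C1 | starting material
14 | ethyl 4-diazo-3,5-dioxocyclohexane-1-carboxylate | CCOC(=O)C1CC(=O)C(=[N+]=[N-])C(=O)C1 | intermediate
15 | O–H insertion product, 2-alkoxy-1,3-dione with TES still on the C2 oxygen (formed in the flask) | COc1cc([C@H](O[Si](CC)(CC)CC)[C@@H](OC2C(=O)CC(C(=O)OCC)CC2=O)CO[Si](C(C)C)(C(C)C)C(C)C)cc(OC)c1O[Si](C(C)C)(C(C)C)C(C)C | intermediate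
16 | 2-alkoxy-1,3-dione with free benzylic hydroxyl (formed in the flask) | COc1cc([C@H](O)[C@@H](OC2C(=O)CC(C(=O)OCC)CC2=O)CO[Si](C(C)C)(C(C)C)C(C)C)cc(OC)c1O[Si](C(C)C)(C(C)C)C(C)C | intermediate
17 | ethyl (2S,3S)-2-Ar-5-oxo-3-(triisopropylsilyloxymethyl)-2,3,5,6,7,8-hexahydro-1,4-benzodioxine-7-carboxylate, C7 epimers | COc1cc([C@@H]2OC3=C(O[C@H]2CO[Si](C(C)C)(C(C)C)C(C)C)C(=O)CC(C(=O)OCC)C3)cc(OC)c1O[Si](C(C)C)(C(C)C)C(C)C | intermediate
18 | C5-trimethylsilyloxy C5=C6 dienol ether of 17 (formed in the flask) | COc1cc([C@@H]2OC3=C(O[C@H]2CO[Si](C(C)C)(C(C)C)C(C)C)C(O[Si](C)(C)C)=CC(C(=O)OCC)C3)cc(OC)c1O[Si](C(C)C)(C(C)C)C(C)C | intermediate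
19 | C6=C7 dehydro derivative of 17, cross-conjugated dienone (formed in the flask) | COc1cc([C@@H]2OC3=C(O[C@H]2CO[Si](C(C)C)(C(C)C)C(C)C)C(=O)C=C(C(=O)OCC)C3)cc(OC)c1O[Si](C(C)C)(C(C)C)C(C)C | intermediate
20 | ethyl (2S,3S)-2-Ar-5-hydroxy-3-(triisopropylsilyloxymethyl)-2,3-dihydro-1,4-benzodioxine-7-carboxylate | COc1cc([C@@H]2Oc3cc(C(=O)OCC)cc(O)c3O[C@H]2CO[Si](C(C)C)(C(C)C)C(C)C)cc(OC)c1O[Si](C(C)C)(C(C)C)C(C)C | intermediate
21 | ethyl (2S,3S)-2-Ar-5-methoxy-3-(triisopropylsilyloxymethyl)-2,3-dihydro-1,4-benzodioxine-7-carboxylate | COc1cc([C@@H]2Oc3cc(C(=O)OCC)cc(OC)c3O[C@H]2CO[Si](C(C)C)(C(C)C)C(C)C)cc(OC)c1O[Si](C(C)C)(C(C)C)C(C)C | intermediate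
22 | [(2S,3S)-2-Ar-5-methoxy-3-(triisopropylsilyloxymethyl)-2,3-dihydro-1,4-benzodioxin-7-yl]methanol | COc1cc([C@@H]2Oc3cc(CO)cc(OC)c3O[C@H]2CO[Si](C(C)C)(C(C)C)C(C)C)cc(OC)c1O[Si](C(C)C)(C(C)C)C(C)C | intermediate
23 | (2S,3S)-2-Ar-5-methoxy-3-(triisopropylsilyloxymethyl)-2,3-dihydro-1,4-benzodioxine-7-carbaldehyde (formed in the flask) | COc1cc([C@@H]2Oc3cc(C=O)cc(OC)c3O[C@H]2CO[Si](C(C)C)(C(C)C)C(C)C)cc(OC)c1O[Si](C(C)C)(C(C)C)C(C)C | intermediate
24 | ethyl (E)-3-[(2S,3S)-2-Ar-5-methoxy-3-(triisopropylsilyloxymethyl)-2,3-dihydro-1,4-benzodioxin-7-yl]prop-2-enoate | COc1cc([C@@H]2Oc3cc(/C=C/C(=O)OCC)cc(OC)c3O[C@H]2CO[Si](C(C)C)(C(C)C)C(C)C)cc(OC)c1O[Si](C(C)C)(C(C)C)C(C)C | intermediate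
25 | (E)-3-[(2S,3S)-2-Ar-5-methoxy-3-(triisopropylsilyloxymethyl)-2,3-dihydro-1,4-benzodioxin-7-yl]prop-2-en-1-ol | COc1cc([C@@H]2Oc3cc(/C=C/CO)cc(OC)c3O[C@H]2CO[Si](C(C)C)(C(C)C)C(C)C)cc(OC)c1O[Si](C(C)C)(C(C)C)C(C)C | intermediate
26 | (E)-3-[(2S,3S)-2-(4-hydroxy-3,5-dimethoxyphenyl)-3-(hydroxymethyl)-5-methoxy-2,3-dihydro-1,4-benzodioxin-7-yl]prop-2-en-1-ol | COc1cc([C@@H]2Oc3cc(/C=C/CO)cc(OC)c3O[C@H]2CO)cc(OC)c1O | target

Total step count: 14.
Longest linear sequence: 12 steps (1 → 2 → 8 → 9 → 11 → 12 → 17 → 20 → 21 → 22 → 24 → 25 → 26).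

Steps most likely to fail

**Step 8.**
- What may go wrong:
  - The secondary hydroxyl, crowded by two silyl ethers, may capture the carbene slowly. Carbene dimerisation, Wolff rearrangement, attack on ring A, or a second insertion into the acidic enol O–H of 15 could then take over.
  - In the acid stage, ionisation at the benzylic C2 could erode the trans relationship.
- Fallback (ring B brought in already aromatic, known chemistry only). It sets out from 3 and 2 and comes back at 21. Auxiliary 3 is acylated with bromoacetyl bromide (n-BuLi, THF, −78 °C) to the bromoacetyl imide F1. Purchased ethyl 3-bromo-4-hydroxy-5-methoxybenzoate (CCOC(=O)c1cc(Br)c(O)c(OC)c1) displaces the bromide (K2CO3, acetone) to give the aryloxyacetyl imide F2, in which O4–C4a already exists. The boron-mediated syn aldol of step 3 with 2 gives the syn aldol adduct F3. LiBH4 reduces the imide faster than the aryl ester and releases the 1,3-diol F4, and TIPSCl with imidazole caps the primary hydroxyl to give the bromo alcohol F5. An intramolecular Buchwald–Hartwig etherification (Pd(OAc)2, 2-(di-tert-butylphosphino)-1,1'-binaphthyl, Cs2CO3, toluene, 80 °C) then joins the benzylic oxygen to the brominated carbon (O1–C8a), again at oxygen, and delivers 21.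

**Step 9.**
- What may go wrong:
  - Enolisation may be incomplete or unselective because of competition from the ester α-hydrogen.
  - The silyl dienol ether may hydrolyse before palladation.
  - β-Hydride elimination may be sluggish at the ester-bearing carbon.
- Fallback (no enolate, no palladium). It sets out from 17 and comes back at 22. Iodine (2 equiv) in methanol at reflux, the classical oxidative aromatisation of cyclohexenones to anisoles, should take 17 directly to 21 and make step 10 unnecessary. Part of the material would exchange its ester with the solvent to the methyl ester F6. The conditions of step 11 reduce both esters to the same alcohol 22. This shorter path is held in reserve for two reasons: the hydrogen iodide it generates threatens the primary silyl ether, and it lets methanol exchange into the vinylogous ester.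

**Step 6.**
- What may go wrong: the TES group may migrate to the freshly released neighbouring hydroxyl, or be lost on the catalyst or on handling. Either would scramble the regiochemistry of the annulation.
- Fallback (an acetal mask that cannot migrate). It sets out from 10, with step 5 stopped after the first silylation, and comes back at 16. Ethyl vinyl ether with catalytic pyridinium p-toluenesulfonate in CH2Cl2 converts 10 into the 1-ethoxyethyl acetal F7 (mixture at the acetal carbon). Hydrogenolysis (H2, Pd/C, EtOAc) gives the free alcohol F8. Rh2(OAc)4 with 14 in PhF gives the alkoxy dione F9. TsOH·H2O in the same flask cleaves the acetal to 16, which closes to 17 as in step 8.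

Further compounds
F1 | step 8 | (R)-4-benzyl-3-(bromoacetyl)oxazolidin-2-one | O=C(CBr)N1C(=O)OC[C@H]1Cc1ccccc1
F2 | step 8 | ethyl 4-{2-[(R)-4-benzyl-2-oxooxazolidin-3-yl]-2-oxoethoxy}-3-bromo-5-methoxybenzoate | CCOC(=O)c1cc(Br)c(OCC(=O)N2C(=O)OC[C@H]2Cc2ccccc2)c(OC)c1
F3 | step 8 | (2R,3S) syn aldol adduct of F2 and 2 | COc1cc([C@H](O)[C@@H](Oc2c(Br)cc(C(=O)OCC)cc2OC)C(=O)N2C(=O)OC[C@H]2Cc2ccccc2)cc(OC)c1O[Si](C(C)C)(C(C)C)C(C)C
F4 | step 8 | ethyl 4-{[(1S,2S)-1-Ar-1,3-dihydroxypropan-2-yl]oxy}-3-bromo-5-methoxybenzoate | COc1cc([C@H](O)[C@@H](Oc2c(Br)cc(C(=O)OCC)cc2OC)CO)cc(OC)c1O[Si](C(C)C)(C(C)C)C(C)C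
F5 | step 8 | primary TIPS ether of F4 | COc1cc([C@H](O)[C@@H](Oc2c(Br)cc(C(=O)OCC)cc2OC)CO[Si](C(C)C)(C(C)C)C(C)C)cc(OC)c1O[Si](C(C)C)(C(C)C)C(C)C
F6 | step 9 | methyl ester analogue of 21 | COc1cc([C@@H]2Oc3cc(C(=O)OC)cc(OC)c3O[C@H]2CO[Si](C(C)C)(C(C)C)C(C)C)cc(OC)c1O[Si](C(C)C)(C(C)C)C(C)C
F7 | step 6 | 1-ethoxyethyl acetal of 10 (benzylic oxygen; acetal epimers) | COc1cc([C@H](OC(C)OCC)[C@@H](OCc2ccccc2)CO[Si](C(C)C)(C(C)C)C(C)C)cc(OC)c1O[Si](C(C)C)(C(C)C)C(C)C
F8 | step 6 | (1S,2S)-1-Ar-1-(1-ethoxyethoxy)-3-(triisopropylsilyloxy)propan-2-ol | COc1cc([C@H](OC(C)OCC)[C@@H](O)CO[Si](C(C)C)(C(C)C)C(C)C)cc(OC)c1O[Si](C(C)C)(C(C)C)C(C)C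
F9 | step 6 | O–H insertion product of F8 and 14 | COc1cc([C@H](OC(C)OCC)[C@@H](OC2C(=O)CC(C(=O)OCC)CC2=O)CO[Si](C(C)C)(C(C)C)C(C)C)cc(OC)c1O[Si](C(C)C)(C(C)C)C(C)C
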